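**Assumption:** the target is read as 12‑O‑acetylchlorovulone II, (12R) by CIP analysis of the SMILES, with 5E,7E,14Z alkenes; prostanoid numbering (C1 ester … C20) is used in the text. The QuinoxP* antipode in step 2 is the one that delivers the (R)‑boronate; (S,S) is written on the basis of the reported sense for Z‑carbonates, which I have not re‑verified.

**Retrosynthetic overview**
1. Target 24 ⇐ 12‑alcohol 23 ⇐ TES ether 22 (acetylation last).
2. The only ring is closed late by Rh‑catalysed intramolecular cis‑hydroacylation: the C8–C9 bond forms from a (Z)‑configured 2‑chloro‑enal onto an enyne alkyne, which also sets 7E.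
3. The enyne comes from a Sonogashira coupling (C6–C7); the C9–C11 chloro‑enal arm from a Still–Gennari‑type chloro‑HWE on an α‑silyloxy aldehyde.
4. C12 and the 14Z alkene are set together by chirality‑transfer allylboration of an ynone with an α‑chiral allylboronate (no aldol condensation, no addition to a preformed cyclopentenone).
5. Ring order: acyclic until step 12, where the single cyclopentenone ring is formed.

**Route**

Step 1
Reactants: 1 (2Z)-oct-2-en-1-ol
Product: 2 methyl (2Z)-oct-2-en-1-yl carbonate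
Conditions: ClCO2Me, pyridine, CH2Cl2, 0 °C
Reagents that add atoms: methyl chloroformate COC(=O)Cl
Why: Simple O‑acylation turns the allylic alcohol into the carbonate leaving group needed for Cu‑catalysed allylic substitution, with the Z alkene untouched.

Step 2
Reactants: 2 methyl (2Z)-oct-2-en-1-yl carbonate
Product: 3 4,4,5,5-tetramethyl-2-[(3R)-oct-1-en-3-yl]-1,3,2-dioxaborolane
Conditions: Cu(O-t-Bu) (5 mol %), (S,S)-QuinoxP* (5 mol %), B2pin2, THF, 0 °C
Reagents that add atoms: bis(pinacolato)diboron CC1(C)OB(OC1(C)C)B1OC(C)(C)C(C)(C)O1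
Why: Cu‑catalysed enantioselective γ‑selective (SN2′) allylic borylation of a Z‑allylic carbonate, in which the chiral bisphosphine–boryl copper species chooses the alkene face and so sets the C–B stereocentre as R.

Step 3
Reactants: 4 ethyl 2,2-diethoxyacetate; 5 ethynylmagnesium bromide
Product: 7 1,1-diethoxybut-3-yn-2-one, via magnesium hemiketalate 6 (not isolated)
Conditions: THF, −78 → −40 °C; cold aq. NH4Cl
Reagents that add atoms: none
Why: Acetylide addition to an α,α‑dialkoxy ester stops at the chelated tetrahedral magnesium alkoxide, which collapses to the ynone only on quench, so over‑addition is avoided.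

Step 4
Reactants: 7 1,1-diethoxybut-3-yn-2-one; 3 4,4,5,5-tetramethyl-2-[(3R)-oct-1-en-3-yl]-1,3,2-dioxaborolane
Product: 9 (2S,4Z)-1,1-diethoxy-2-ethynyldec-4-en-2-ol, via borate ester 8 (not isolated)
Conditions: neat (or PhMe, 2 M), 40 °C, 48 h; aq. NH4Cl; AgNO3–SiO2 chromatography
Reagents that add atoms: none
Why: Allylboration of the activated ynone through a closed Zimmerman–Traxler chair with 1,3‑chirality transfer from the α‑chiral allylboronate (Hoffmann type): the slim ethynyl group lies axial on the carbonyl carbon, the branched acetal equatorial and the α‑pentyl group axial, so (R)‑3 delivers C13 to one ketone face only, creating C12 (2S here, 12R in the target) and the 14Z alkene in the same event; the minor E product has the opposite configuration and is removed.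

Step 5
Reactants: 9 (2S,4Z)-1,1-diethoxy-2-ethynyldec-4-en-2-ol
Product: 12 (2S,4Z)-2-ethynyl-2-[(triethylsilyl)oxy]dec-4-enal, via silyl ether acetal 10 (not isolated), via collidinium salt 11 (not isolated)
Conditions: TESOTf (3 equiv), 2,4,6-collidine (4 equiv), CH2Cl2, −40 → 0 °C; then H2O, rt
Reagents that add atoms: triethylsilyl trifluoromethanesulfonate CC[Si](CC)(CC)OS(=O)(=O)C(F)(F)F; water O
Why: The silyl triflate first silylates the tertiary alcohol and then ionises the diethyl acetal to a collidinium N,O‑acetal that water hydrolyses to the aldehyde (silyl triflate/pyridine‑base acetal cleavage), conditions that spare the new silyl ether; the quaternary centre cannot epimerise.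

Step 6
Reactants: 13 methyl 2-[bis(2,2,2-trifluoroethoxy)phosphoryl]acetate
Product: 14 methyl 2-[bis(2,2,2-trifluoroethoxy)phosphoryl]-2-chloroacetate
Conditions: SO2Cl2 (1.0 equiv), CH2Cl2, 0 °C → rt
Reagents that add atoms: sulfuryl chloride ClS(Cl)(=O)=O
Why: Electrophilic α‑chlorination of the active methylene of a phosphonoacetate with one equivalent of sulfuryl chloride gives the mono‑chloro Still–Gennari‑type reagent.

Step 7
Reactants: 12 (2S,4Z)-2-ethynyl-2-[(triethylsilyl)oxy]dec-4-enal; 14 methyl 2-[bis(2,2,2-trifluoroethoxy)phosphoryl]-2-chloroacetate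
Product: 15 methyl (2E,4R,6Z)-2-chloro-4-ethynyl-4-[(triethylsilyl)oxy]dodeca-2,6-dienoate
Conditions: 14, KHMDS (0.95 equiv vs 14), 18-crown-6, THF, −78 °C; then 12
Reagents that add atoms: none
Why: Still–Gennari‑type Horner–Wadsworth–Emmons olefination, in which the electron‑poor bis(trifluoroethyl) phosphonate eliminates from the kinetic adduct so that the ester ends cis to the quaternary carbon (2E), the geometry the ring closure needs; it also installs the C10 chlorine, and C12 is untouched.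

Step 8
Reactants: 15 methyl (2E,4R,6Z)-2-chloro-4-ethynyl-4-[(triethylsilyl)oxy]dodeca-2,6-dienoate
Product: 16 (2E,4R,6Z)-2-chloro-4-ethynyl-4-[(triethylsilyl)oxy]dodeca-2,6-dien-1-ol
Conditions: DIBAL-H (2.5 equiv), CH2Cl2, −78 °C; Rochelle salt
Reagents that add atoms: none
Why: DIBAL 1,2‑reduction of the enoate to the allylic alcohol at low temperature leaves the vinyl chloride, terminal alkyne, silyl ether and alkene geometries intact, and is done before the second methyl ester is introduced.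

Step 9
Reactants: 17 methyl hex-5-ynoate
Product: 19 methyl (5E)-6-iodohex-5-enoate, via alkenylzirconocene 18 (not isolated)
Conditions: Cp2Zr(H)Cl, CH2Cl2, rt; then I2, 0 °C
Reagents that add atoms: iodine II
Why: Schwartz hydrozirconation adds H–Zr syn and anti‑Markovnikov to the terminal alkyne, and iodinolysis with retention gives the (E)‑vinyl iodide.

Step 10
Reactants: 16 (2E,4R,6Z)-2-chloro-4-ethynyl-4-[(triethylsilyl)oxy]dodeca-2,6-dien-1-ol; 19 methyl (5E)-6-iodohex-5-enoate
Product: 20 methyl (5E,9R,10E)-11-chloro-12-hydroxy-9-[(2Z)-oct-2-en-1-yl]-9-[(triethylsilyl)oxy]dodeca-5,10-dien-7-ynoate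
Conditions: Pd(PPh3)4 (5 mol %), CuI (10 mol %), Et3N, THF, rt
Reagents that add atoms: none
Why: Sonogashira coupling forms C6–C7 with retention of the E vinyl geometry; the vinyl iodide reacts at room temperature while the vinyl chloride is inert.

Step 11
Reactants: 20 methyl (5E,9R,10E)-11-chloro-12-hydroxy-9-[(2Z)-oct-2-en-1-yl]-9-[(triethylsilyl)oxy]dodeca-5,10-dien-7-ynoate
Product: 21 methyl (5E,9R,10E)-11-chloro-9-[(2Z)-oct-2-en-1-yl]-12-oxo-9-[(triethylsilyl)oxy]dodeca-5,10-dien-7-ynoate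
Conditions: Dess–Martin periodinane, CH2Cl2, 0 °C → rt
Reagents that add atoms: none
Why: Dess–Martin oxidation converts the primary allylic alcohol into the enal under near‑neutral conditions without E/Z isomerisation, keeping the formyl group cis to the quaternary carbon.

Step 12
Reactants: 21 methyl (5E,9R,10E)-11-chloro-9-[(2Z)-oct-2-en-1-yl]-12-oxo-9-[(triethylsilyl)oxy]dodeca-5,10-dien-7-ynoate
Product: 22 methyl (5E,7E)-7-{(2R)-4-chloro-2-[(2Z)-oct-2-en-1-yl]-5-oxo-2-[(triethylsilyl)oxy]cyclopent-3-en-1-ylidene}hept-5-enoate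
Conditions: [Rh(dppe)]2(BF4)2 (10 mol %), acetone (0.02 M), rt → 40 °C
Reagents that add atoms: none
Why: Proposed new method: Rh(I)‑catalysed intramolecular alkyne cis‑hydroacylation is extended to a (Z)‑held 2‑chloro‑2‑enal, proceeding by aldehyde C–H oxidative addition, syn hydrorhodation of the tethered enyne alkyne to a six‑membered acyl‑rhodacycle and C8–C9 reductive elimination, which forms the only ring and places H‑7 cis to the new ketone (7E) while C12 is untouched; the closest known reaction type is the 5‑exo cis‑hydroacylation of 5‑alkynals to (E)‑2‑alkylidenecyclopentanones.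

Step 13
Reactants: 22 methyl (5E,7E)-7-{(2R)-4-chloro-2-[(2Z)-oct-2-en-1-yl]-5-oxo-2-[(triethylsilyl)oxy]cyclopent-3-en-1-ylidene}hept-5-enoate
Product: 23 methyl (5E,7E)-7-{(2R)-4-chloro-2-hydroxy-2-[(2Z)-oct-2-en-1-yl]-5-oxocyclopent-3-en-1-ylidene}hept-5-enoate
Conditions: HF·pyridine, THF/pyridine, 0 °C
Reagents that add atoms: none
Why: Fluoride‑driven cleavage of the tertiary triethylsilyl ether in a buffered, non‑basic medium spares the base‑sensitive cross‑conjugated chlorodienone and gives the 12‑alcohol (chlorovulone II constitution, 12R).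

Step 14
Reactants: 23 methyl (5E,7E)-7-{(2R)-4-chloro-2-hydroxy-2-[(2Z)-oct-2-en-1-yl]-5-oxocyclopent-3-en-1-ylidene}hept-5-enoate
Product: 24 methyl (5E,7E)-7-{(2R)-2-acetoxy-4-chloro-2-[(2Z)-oct-2-en-1-yl]-5-oxocyclopent-3-en-1-ylidene}hept-5-enoate
Conditions: Ac2O, Et3N, DMAP (cat.), CH2Cl2, rt
Reagents that add atoms: acetic anhydride CC(=O)OC(C)=O
Why: DMAP‑catalysed (Steglich‑type) acylation of the tertiary alcohol proceeds at oxygen with retention at C12 and gives the target.

**Compound list**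

1 | (2Z)-oct-2-en-1-ol | CCCCC/C=C\CO | starting material
2 | methyl (2Z)-oct-2-en-1-yl carbonate | CCCCC/C=C\COC(=O)OC | intermediate
3 | 4,4,5,5-tetramethyl-2-[(3R)-oct-1-en-3-yl]-1,3,2-dioxaborolane | C=C[C@H](B1OC(C)(C)C(C)(C)O1)CCCCC | intermediate
4 | ethyl 2,2-diethoxyacetate | CCOC(OCC)C(=O)OCC | starting material
5 | ethynylmagnesium bromide | C#C[Mg]Br | starting material
6 | bromomagnesium 1,1,2-triethoxybut-3-yn-2-olate (tetrahedral adduct) | CCOC(OCC)C(OCC)(C#C)O[Mg]Br | intermediate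
7 | 1,1-diethoxybut-3-yn-2-one | CCOC(OCC)C(=O)C#C | intermediate
8 | 2-{[(3S,5Z)-3-(diethoxymethyl)undec-5-en-1-yn-3-yl]oxy}-4,4,5,5-tetramethyl-1,3,2-dioxaborolane | CCCCC/C=C\C[C@@](C#C)(OB1OC(C)(C)C(C)(C)O1)C(OCC)OCC | intermediate
9 | (2S,4Z)-1,1-diethoxy-2-ethynyldec-4-en-2-ol | CCCCC/C=C\C[C@@](C#C)(O)C(OCC)OCC | intermediate
10 | {[(3S,5Z)-3-(diethoxymethyl)undec-5-en-1-yn-3-yl]oxy}triethylsilane | CCCCC/C=C\C[C@@](C#C)(O[Si](CC)(CC)CC)C(OCC)OCC | intermediate
11 | 1-{(2S,4Z)-1-ethoxy-2-ethynyl-2-[(triethylsilyl)oxy]dec-4-en-1-yl}-2,4,6-trimethylpyridinium triflate (C1 epimers) | CCCCC/C=C\C[C@@](C#C)(O[Si](CC)(CC)CC)C(OCC)[n+]1c(C)cc(C)cc1C.[O-]S(=O)(=O)C(F)(F)F | intermediate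
12 | (2S,4Z)-2-ethynyl-2-[(triethylsilyl)oxy]dec-4-enal | CCCCC/C=C\C[C@@](C#C)(O[Si](CC)(CC)CC)C=O | intermediate
13 | methyl 2-[bis(2,2,2-trifluoroethoxy)phosphoryl]acetate | COC(=O)CP(=O)(OCC(F)(F)F)OCC(F)(F)F | starting material
14 | methyl 2-[bis(2,2,2-trifluoroethoxy)phosphoryl]-2-chloroacetate | COC(=O)C(Cl)P(=O)(OCC(F)(F)F)OCC(F)(F)F | intermediate
15 | methyl (2E,4R,6Z)-2-chloro-4-ethynyl-4-[(triethylsilyl)oxy]dodeca-2,6-dienoate | CCCCC/C=C\C[C@@](C#C)(O[Si](CC)(CC)CC)/C=C(/Cl)C(=O)OC | intermediate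
16 | (2E,4R,6Z)-2-chloro-4-ethynyl-4-[(triethylsilyl)oxy]dodeca-2,6-dien-1-ol | CCCCC/C=C\C[C@@](C#C)(O[Si](CC)(CC)CC)/C=C(/Cl)CO | intermediate
17 | methyl hex-5-ynoate | COC(=O)CCCC#C | starting material
18 | chlorido[(1E)-6-methoxy-6-oxohex-1-en-1-yl]zirconocene (Cp drawn η1) | COC(=O)CCC/C=C/[Zr](Cl)(C1C=CC=C1)C1C=CC=C1 | intermediate
19 | methyl (5E)-6-iodohex-5-enoate | COC(=O)CCC/C=C/I | intermediate
20 | methyl (5E,9R,10E)-11-chloro-12-hydroxy-9-[(2Z)-oct-2-en-1-yl]-9-[(triethylsilyl)oxy]dodeca-5,10-dien-7-ynoate | CCCCC/C=C\C[C@@](C#C/C=C/CCCC(=O)OC)(O[Si](CC)(CC)CC)/C=C(/Cl)CO | intermediate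
21 | methyl (5E,9R,10E)-11-chloro-9-[(2Z)-oct-2-en-1-yl]-12-oxo-9-[(triethylsilyl)oxy]dodeca-5,10-dien-7-ynoate | CCCCC/C=C\C[C@@](C#C/C=C/CCCC(=O)OC)(O[Si](CC)(CC)CC)/C=C(/Cl)C=O | intermediate
22 | methyl (5E,7E)-7-{(2R)-4-chloro-2-[(2Z)-oct-2-en-1-yl]-5-oxo-2-[(triethylsilyl)oxy]cyclopent-3-en-1-ylidene}hept-5-enoate | CCCCC/C=C\C[C@@]1(O[Si](CC)(CC)CC)C=C(Cl)C(=O)/C1=C/C=C/CCCC(=O)OC | intermediate
23 | methyl (5E,7E)-7-{(2R)-4-chloro-2-hydroxy-2-[(2Z)-oct-2-en-1-yl]-5-oxocyclopent-3-en-1-ylidene}hept-5-enoate | CCCCC/C=C\C[C@@]1(O)C=C(Cl)C(=O)/C1=C/C=C/CCCC(=O)OC | intermediate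
24 | methyl (5E,7E)-7-{(2R)-2-acetoxy-4-chloro-2-[(2Z)-oct-2-en-1-yl]-5-oxocyclopent-3-en-1-ylidene}hept-5-enoate | CCCCC/C=C\C[C@@]1(OC(C)=O)C=C(Cl)C(=O)/C1=C/C=C/CCCC(=O)OC | target

**Totals**

Total step count: 14. Longest linear sequence: 11 steps (1, 2, 4, 5, 7, 8, 10, 11, 12, 13, 14) from (2Z)-oct-2-en-1-ol; 10 from ethyl 2,2-diethoxyacetate.

**Three steps most likely to fail, with fallbacks**

Step 12 (Rh hydroacylation). The 2‑chloro‑enal may decarbonylate or isomerise before the alkyne inserts. The fallback sets out from 21 and comes back at 22. Pinnick oxidation of 21 gives (2E,4R,7E)-2-chloro-12-methoxy-4-[(2Z)-oct-2-en-1-yl]-12-oxo-4-[(triethylsilyl)oxy]dodeca-2,7-dien-5-ynoic acid F8. Diphenyl diselenide and tributylphosphine convert it into the Se‑phenyl selenoester F9. Slow addition of Bu3SnH/AIBN then generates the α‑chlorovinyl acyl radical, which closes 5‑exo‑dig on the enyne alkyne; reduction of the dienyl radical gives 22 as a 7E/7Z mixture that is equilibrated to 7E with catalytic iodine. This is a radical ring closure in place of the organometallic one.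

Step 4 (chirality‑transfer allylboration). The ketone may react slowly with the secondary boronate, the Z/E ratio may be modest, or the facial selectivity may be lower than the chair model predicts. The fallback sets out from 4 and comes back at 9, with catalyst control of C12 and the Z alkene made by semihydrogenation. Compound 4 and lithium (trimethylsilyl)acetylide give 1,1-diethoxy-4-(trimethylsilyl)but-3-yn-2-one F1. Separately, commercial oct-2-yn-1-ol is converted into methyl oct-2-yn-1-yl carbonate F2, and Cu‑catalysed SN2′ borylation with B2pin2 gives the allenylboronate 4,4,5,5-tetramethyl-2-(octa-1,2-dien-3-yl)-1,3,2-dioxaborolane F3. A chiral 3,3′‑dibromo‑BINOL‑catalysed propargylation of F1 with F3 (the enantiomer of catalyst chosen for 2S) gives (2S)-1,1-diethoxy-2-[(trimethylsilyl)ethynyl]dec-4-yn-2-ol F4. Lindlar hydrogenation reduces only the dialkyl alkyne, giving (2S,4Z)-1,1-diethoxy-2-[(trimethylsilyl)ethynyl]dec-4-en-2-ol F5, and K2CO3/MeOH removes the C‑silyl group to give 9.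

Step 7 (chloro‑HWE geometry). With the very hindered α‑quaternary aldehyde the reagent may not give the ester cis to C12 cleanly. The fallback sets out from 12 and comes back at 16, accepting the thermodynamic geometry first and correcting it photochemically. A standard HWE reaction of 12 with commercial triethyl 2-chloro-2-phosphonoacetate (NaH, THF) gives mainly ethyl (2Z,4R,6Z)-2-chloro-4-ethynyl-4-[(triethylsilyl)oxy]dodeca-2,6-dienoate F6, with the ester trans to C12. Triplet‑sensitised irradiation (thioxanthone, 365 nm) then drives it towards the twisted, deconjugated ethyl (2E,4R,6Z)-2-chloro-4-ethynyl-4-[(triethylsilyl)oxy]dodeca-2,6-dienoate F7, with recycling of recovered F6. DIBAL‑H reduction of F7 gives 16.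

**Further compounds**

F1 | step 4 | 1,1-diethoxy-4-(trimethylsilyl)but-3-yn-2-one | CCOC(OCC)C(=O)C#C[Si](C)(C)C
F2 | step 4 | methyl oct-2-yn-1-yl carbonate | CCCCCC#CCOC(=O)OC
F3 | step 4 | 4,4,5,5-tetramethyl-2-(octa-1,2-dien-3-yl)-1,3,2-dioxaborolane | C=C=C(CCCCC)B1OC(C)(C)C(C)(C)O1
F4 | step 4 | (2S)-1,1-diethoxy-2-[(trimethylsilyl)ethynyl]dec-4-yn-2-ol | CCCCCC#CC[C@@](C#C[Si](C)(C)C)(O)C(OCC)OCC
F5 | step 4 | (2S,4Z)-1,1-diethoxy-2-[(trimethylsilyl)ethynyl]dec-4-en-2-ol | CCCCC/C=C\C[C@@](C#C[Si](C)(C)C)(O)C(OCC)OCC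
F6 | step 7 | ethyl (2Z,4R,6Z)-2-chloro-4-ethynyl-4-[(triethylsilyl)oxy]dodeca-2,6-dienoate | CCCCC/C=C\C[C@@](C#C)(O[Si](CC)(CC)CC)/C=C(\Cl)C(=O)OCC
F7 | step 7 | ethyl (2E,4R,6Z)-2-chloro-4-ethynyl-4-[(triethylsilyl)oxy]dodeca-2,6-dienoate | CCCCC/C=C\C[C@@](C#C)(O[Si](CC)(CC)CC)/C=C(/Cl)C(=O)OCC
F8 | step 12 | (2E,4R,7E)-2-chloro-12-methoxy-4-[(2Z)-oct-2-en-1-yl]-12-oxo-4-[(triethylsilyl)oxy]dodeca-2,7-dien-5-ynoic acid | CCCCC/C=C\C[C@@](C#C/C=C/CCCC(=O)OC)(O[Si](CC)(CC)CC)/C=C(/Cl)C(=O)O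
F9 | step 12 | Se-phenyl (2E,4R,7E)-2-chloro-12-methoxy-4-[(2Z)-oct-2-en-1-yl]-12-oxo-4-[(triethylsilyl)oxy]dodeca-2,7-dien-5-yneselenoate | CCCCC/C=C\C[C@@](C#C/C=C/CCCC(=O)OC)(O[Si](CC)(CC)CC)/C=C(/Cl)C(=O)[Se]c1ccccc1
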